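Count amounts in mM, not in percent of the charge, and the two runs look alike while solid is left.

| flask | solid substrate | gas | remark | time |
|---|---|---|---|---|
| Saturday's | 5 mM | 0.32 mM (held) | run made earlier |  |
| Tuesday's | 7.5 mM | 0.32 mM (held) | run made earlier |  |
| flask | 10 mM | 0.32 mM (held) |  | 3.0 d |

| run | time / d | product / % | solid substrate / % |
|---|---|---|---|
| Saturday's | 0.208 | 0 | 70 |
| Saturday's | 0.500 | 10 | 41 |
| Saturday's | 1.04 | 44 | 3 |
| Saturday's | 1.67 | 67 | 0 |
| Saturday's | 2.00 | 73 | 0 |
| Saturday's | 3.00 | 84 | 1 |
| Saturday's | 4.00 | 90 | 0 |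
| Tuesday's | 0.250 | 2 | 76 |
| Tuesday's | 0.417 | 8 | 67 |
| Tuesday's | 0.625 | 13 | 54 |
| Tuesday's | 1.04 | 28 | 35 |
| Tuesday's | 1.67 | 55 | 8 |
| Tuesday's | 2.50 | 79 | 0 |
| Tuesday's | 4.00 | 90 | 4 |

(readings scatter by 1.5 percentage points)

- as a solid, counted per litre of solution: solid substrate
- at the start none of the solid substrate is in solution
- at the start none of the gas is in solution

1. amount of product in percent of the solid substrate charged, at 8.0 h, 20 h, 40 h and 3.0 d

At 1.04 d, Saturday's run has lost 4.85 mM of solid substrate and Tuesday's run 4.87 mM. So take a bench rule: while solid is left and gas is held at 0.32 mM, a new flask copies the earlier runs in mM. The crawl 3.21 mM d⁻¹, the steady loss of solid substrate per litre and day, is read from Tuesday's run between 1.04 d and 1.67 d. It is a zero-order stretch.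

Apply the rule to the flask. At 40 h, Tuesday's run holds 4.12 mM of product, which is 41.2 % of the flask's charge.

Now find the border. By the rule, the flask then has 3.10 mM of solid left, and dividing by the crawl puts its end at 2.63 d. That is earlier than 3.0 d, so the last point lies beyond the rule.

For that point, use the hold-up: solid lost minus product. In Tuesday's run it is 2.77 mM at 1.67 d. In Saturday's run, with solid down to 3 %, it shrinks from 2.65 mM to 1.65 mM in 0.630 d. Scaled by that ratio, the estimated hold-up of the flask comes to 2.11 mM at 3.0 d, so your reckoning gives 78.9 % of product.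

The forecast reads 3 %, 15 %, 41 % and 80 %, on the ground that “Loss therefore doesn't depend on charge while solid remains”. At 3.0 d, your figure lies slightly below it.

The flask gives 2.67 %, 14.6 %, 39.8 % and 79.1 %. At 3.00 d, starting material stands at 20.9 % of the charge.

    2 partner → homo dimer (k = 0.260 M⁻¹ s⁻¹)
    solid substrate ⇌ starting material, rate k2*(cs2 - [starting material]) while solid is left; crystals form when [starting material] > cs2 (solubility = 4.70 mM, k = 2.10 × 10⁻⁵ s⁻¹)
    starting material + partner → product, rate k3*[starting material]^1.5*[partner]^0.5 (k = 0.0140 M⁻¹ s⁻¹)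
    gas ⇌ partner, rate k4*(csat - [partner]) (kL = 0.00110 s⁻¹)

At 1.50 d, the flask has 3.59 mM of solid substrate. At the crawl that reckons to 1.12 d, which puts the end at 2.62 d, and at 3.00 d the flask shows 0 % solid substrate.

The readings come from a simulation on assumed constants; noise was put on by code.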